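Numbering the lactone O1, C2(=O), C3(Me), C4(OSO3H), C5 and the chain C6, C7(HMe) onward, the route rests on disconnecting ring bond C4–C5. One intramolecular Heck vinylation of a (Z)-enol ester closes the butenolide 5-exo and, through syn insertion and syn loss of H-5, converts the Z unit O1–C5H=C6H–C7 into the exocyclic C5=C6 alkene with C7 cis to C4 and trans to O1, the hindered E geometry of the target, while leaving bromine on C4 for the later enol sulfate. The precursor is the 3,3-dibromo-2-methylacrylate of the full-chain (Z)-alk-1-en-1-ol, obtained by ruthenium-catalysed addition of the acid to a citronellal-derived terminal alkyne already carrying the bisfuran.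

Key step: step 13

Remark: the target is drawn as the free hydrogen sulfate; that neutral form is listed as the last product, although in practice it would be stored as its sodium salt.

Step 1
Reactants: 1 ethyl pyruvate
Product: 2 ethyl 3,3-dibromo-2-methylprop-2-enoate
Conditions: CBr4 (2 equiv), PPh3 (4 equiv), CH2Cl2, 0 °C
Reagents that add atoms: carbon tetrabromide, BrC(Br)(Br)Br
Why: Ramirez dibromo-olefination, in which the ylide formed from CBr4 and PPh3 should react in a Wittig reaction with the activated ketone carbonyl of the α-keto ester and leave the ester untouched.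

Step 2
Reactants: 2 ethyl 3,3-dibromo-2-methylprop-2-enoate
Product: 3 3,3-dibromo-2-methylprop-2-enoic acid
Conditions: LiOH·H2O (1.5 equiv), THF/H2O, 0 °C; then 1 M HCl to pH 2
Reagents that add atoms: lithium hydroxide, [Li+].[OH-]
Why: Ester saponification, expected to outrun conjugate addition because the tetrasubstituted β-carbon is shielded by two bromines and the carboxylate, once formed, deactivates the acrylate.

Step 3
Reactants: 4 3-bromofuran; 5 4-bromo-2-furaldehyde
Product: 7 (4-bromofuran-2-yl)(furan-3-yl)methanol (racemic), via 3-furyllithium 6 (not isolated)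
Conditions: 4, n-BuLi, Et2O, −78 °C; then 5, −78 °C; H2O
Reagents that add atoms: none
Why: Bromine–lithium exchange gives 3-furyllithium, which holds its position at −78 °C and should add 1,2 to the aldehyde much faster than it exchanges with the ring bromide of 5; the new carbinol centre is racemic and is removed in step 4.

Step 4
Reactants: 7 (4-bromofuran-2-yl)(furan-3-yl)methanol
Product: 8 4-bromo-2-(furan-3-ylmethyl)furan
Conditions: Et3SiH (3 equiv), CF3CO2H (3 equiv), CH2Cl2, −20 → 0 °C, 7 added slowly
Reagents that add atoms: none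
Why: Ionic hydrogenation, in which acid ionises the doubly furyl-stabilised carbinol and excess silane traps the cation, with inverse addition keeping the cation dilute so that Friedel–Crafts oligomerisation of the furans is suppressed.

Step 5
Reactants: 9 (S)-citronellal
Product: 11 (3S)-3,7-dimethyloct-6-en-1-yne, via alkenyl nonaflate 10 (not isolated)
Conditions: C4F9SO2F (1.3 equiv), phosphazene base P2-Et (2.4 equiv), DMF, −20 °C → rt
Reagents that add atoms: none
Why: One-pot aldehyde-to-alkyne conversion through an alkenyl nonaflate, in which the base enolises the aldehyde, the enolate is O-sulfonylated, and a second equivalent of base eliminates nonaflate toward the only β-hydrogen (the vinylic one), so the C3 stereocentre is carried through unchanged.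

Step 6
Reactants: 11 (3S)-3,7-dimethyloct-6-en-1-yne
Product: 13 [(3S)-3,7-dimethyloct-6-en-1-yn-1-yl]tri(propan-2-yl)silane, via lithium acetylide 12 (not isolated)
Conditions: n-BuLi, THF, −78 °C; i-Pr3SiOTf, −78 → 0 °C
Reagents that add atoms: triisopropylsilyl trifluoromethanesulfonate, CC(C)[Si](OS(=O)(=O)C(F)(F)F)(C(C)C)C(C)C
Why: Deprotonation of the terminal alkyne and C-silylation of the acetylide; the bulky silyl group shields the alkyne from 9-BBN and from palladium-mediated alkynylation in step 10.

Step 7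
Reactants: 13 [(3S)-3,7-dimethyloct-6-en-1-yn-1-yl]tri(propan-2-yl)silane
Product: 14 (2E,6S)-2,6-dimethyl-8-[tri(propan-2-yl)silyl]oct-2-en-7-yn-1-ol
Conditions: SeO2 (0.3 equiv), t-BuOOH (3 equiv), salicylic acid (0.1 equiv), CH2Cl2, 0 °C → rt
Reagents that add atoms: selenium dioxide, O=[Se]=O (transfers the oxygen atom); tert-butyl hydroperoxide, CC(C)(C)OO (terminal oxidant that regenerates SeO2)
Why: Riley allylic oxidation (ene reaction then [2,3]-sigmatropic shift), which on a trisubstituted gem-dimethyl alkene should hydroxylate the E methyl group and give the E allylic alcohol, any enal from over-oxidation being separable.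

Step 8
Reactants: 14 (2E,6S)-2,6-dimethyl-8-[tri(propan-2-yl)silyl]oct-2-en-7-yn-1-ol
Product: 15 [(3S,6E)-8-bromo-3,7-dimethyloct-6-en-1-yn-1-yl]tri(propan-2-yl)silane
Conditions: CBr4, PPh3, CH2Cl2, 0 °C
Reagents that add atoms: carbon tetrabromide, BrC(Br)(Br)Br
Why: Appel reaction, a neutral SN2 displacement of the oxyphosphonium at the primary allylic carbon that should preserve the alkene geometry and the silyl alkyne.

Step 9
Reactants: 15 [(3S,6E)-8-bromo-3,7-dimethyloct-6-en-1-yn-1-yl]tri(propan-2-yl)silane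
Product: 16 [(3S,6E)-3,7-dimethyldeca-6,9-dien-1-yn-1-yl]tri(propan-2-yl)silane
Conditions: CH2=CHMgBr (2 equiv), CuI (10 mol%), THF, −30 → 0 °C
Reagents that add atoms: vinylmagnesium bromide, C=C[Mg]Br
Why: Copper-catalysed coupling of a Grignard reagent with a primary allylic bromide, which in THF should substitute at the unhindered CH2Br terminus and give the skipped diene with the E alkene retained.

Step 10
Reactants: 16 [(3S,6E)-3,7-dimethyldeca-6,9-dien-1-yn-1-yl]tri(propan-2-yl)silane; 8 4-bromo-2-(furan-3-ylmethyl)furan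
Product: 18 {(3S,6E)-10-[5-(furan-3-ylmethyl)furan-3-yl]-3,7-dimethyldec-6-en-1-yn-1-yl}tri(propan-2-yl)silane, via B-alkyl-9-BBN borane 17 (not isolated)
Conditions: 9-BBN-H dimer (0.55 equiv), THF, 0 °C → rt; then 8, Pd(OAc)2 (5 mol%), SPhos (10 mol%), 3 M aq. K3PO4, 60 °C
Reagents that add atoms: none
Why: 9-BBN should hydroborate the monosubstituted alkene anti-Markovnikov far faster than the trisubstituted alkene or the shielded silyl alkyne, and B-alkyl Suzuki–Miyaura coupling of the borane with the furyl bromide then forms the sp3–sp2 bond.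

Step 11
Reactants: 18 {(3S,6E)-10-[5-(furan-3-ylmethyl)furan-3-yl]-3,7-dimethyldec-6-en-1-yn-1-yl}tri(propan-2-yl)silane
Product: 19 2-(furan-3-ylmethyl)-4-[(4E,8S)-4,8-dimethyldec-4-en-9-yn-1-yl]furan
Conditions: Bu4NF (1.5 equiv), THF, 0 °C → rt
Reagents that add atoms: none
Why: Fluoride-induced cleavage of the alkynyl C–Si bond, under conditions that leave the propargylic stereocentre, the furans and the alkene alone.

Step 12
Reactants: 19 2-(furan-3-ylmethyl)-4-[(4E,8S)-4,8-dimethyldec-4-en-9-yn-1-yl]furan; 3 3,3-dibromo-2-methylprop-2-enoic acid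
Product: 20 (1Z,3S,6E)-10-[5-(furan-3-ylmethyl)furan-3-yl]-3,7-dimethyldeca-1,6-dien-1-yl 3,3-dibromo-2-methylprop-2-enoate
Conditions: Ru(η3-CH2C(CH3)CH2)2[Ph2P(CH2)4PPh2] (5 mol%), toluene, 60 °C, argon
Reagents that add atoms: none
Why: Ruthenium-catalysed anti-Markovnikov addition of a carboxylic acid to a terminal alkyne, in which carboxylate attack on a ruthenium vinylidene and protonolysis should deliver the (Z)-alk-1-enyl ester, the C–Br bonds being inert to divalent ruthenium.

Step 13
Reactants: 20 (1Z,3S,6E)-10-[5-(furan-3-ylmethyl)furan-3-yl]-3,7-dimethyldeca-1,6-dien-1-yl 3,3-dibromo-2-methylprop-2-enoate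
Product: 21 (5E)-4-bromo-5-{(2S,5E)-9-[5-(furan-3-ylmethyl)furan-3-yl]-2,6-dimethylnon-5-en-1-ylidene}-3-methylfuran-2(5H)-one
Conditions: Pd2(dba)3 (5 mol%), P(t-Bu)3 (20 mol%), Ag2CO3 (1.5 equiv), degassed toluene (0.01 M), 80 °C, dark
Reagents that add atoms: none
Why: Proposed new method: zerovalent palladium inserts into the C–Br bond of the CBr2 group that lies cis to the ester carbonyl, the alkenylpalladium (made cationic by Ag2CO3) adds syn across the electron-rich enol ester alkene with C4 bonding to the oxygen-bearing C5 and palladium going to C6, and after rotation about the new C5–C6 single bond syn β-hydride elimination of H-5 releases 21 while Ag2CO3 takes up HBr. The closest known reaction type is the intramolecular Heck cyclisation of alkenyl or aryl halides onto tethered enol ethers and enamides, together with cyclisations of gem-dibromoalkenes under Pd/P(t-Bu)3 in which one C–Br bond survives; an ester-tethered enol ester as the acceptor has not been shown. The butenolide ring (O1, C2, C3, C4, C5) closes in the 5-exo-trig mode through the C4–C5 bond. No stereocentre is created: the C5=C6 geometry follows stereospecifically from syn insertion and syn elimination on the Z enol ester, which leave C7 cis to C4 and trans to O1 (E), and C7 itself is never touched. The step needs 5-exo over 6-endo closure, secured by the short O1–C2–C3 tether, by the preference of cationic palladium to deliver carbon to the oxygen-bearing alkene carbon and by the branched C7 substituent shielding C6, and it needs loss of H-5 in preference to H-7, secured by the activation of H-5 by O1 and by the conjugated dienoate that results. Bulky P(t-Bu)3 keeps oxidative addition reversible, so insertion into the other C–Br bond of 20 or into C4–Br of 21 is not a dead end, Ag2CO3 removes HPdBr before re-addition can equilibrate the alkene, and 80 °C at high dilution lets the minor s-cis ester rotamer react.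

Step 14
Reactants: 21 (5E)-4-bromo-5-{(2S,5E)-9-[5-(furan-3-ylmethyl)furan-3-yl]-2,6-dimethylnon-5-en-1-ylidene}-3-methylfuran-2(5H)-one
Product: 23 (5E)-5-{(2S,5E)-9-[5-(furan-3-ylmethyl)furan-3-yl]-2,6-dimethylnon-5-en-1-ylidene}-4-hydroxy-3-methylfuran-2(5H)-one, via pinacol boronate 22 (not isolated)
Conditions: B2pin2 (1.3 equiv), PdCl2(dppf) (5 mol%), KOAc (3 equiv), 1,4-dioxane, 80 °C; then NaBO3·4H2O (5 equiv), THF/H2O, 0 °C → rt; work-up at pH 4
Reagents that add atoms: sodium perborate, [Na+].[O-]OB=O
Why: Miyaura borylation of the β-bromo enoate followed by oxidation of the alkenyl C–B bond should give the enol (tetronic acid) without exposing the enol lactone to alkoxide nucleophiles that could open the ring or add at C6, attack of peroxoborate at boron being faster than at the lactone carbonyl.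

Step 15
Reactants: 23 (5E)-5-{(2S,5E)-9-[5-(furan-3-ylmethyl)furan-3-yl]-2,6-dimethylnon-5-en-1-ylidene}-4-hydroxy-3-methylfuran-2(5H)-one
Product: 24 (5E)-5-{(2S,5E)-9-[5-(furan-3-ylmethyl)furan-3-yl]-2,6-dimethylnon-5-en-1-ylidene}-3-methyl-2-oxo-2,5-dihydrofuran-4-yl hydrogen sulfate (target, lactone numbering of the overview)
Conditions: SO3·pyridine (3 equiv), pyridine, 0 °C → rt
Reagents that add atoms: sulfur trioxide–pyridine complex, [O-]S(=O)(=O)[n+]1ccccc1
Why: O-Sulfation of the acidic enol with the SO3·pyridine complex, which at or below room temperature should not C-sulfonate the furans (that needs prolonged heating) and, being non-acidic, should preserve the E alkene.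

Compound list
1 | ethyl pyruvate (ethyl 2-oxopropanoate) | CCOC(=O)C(C)=O | starting material
2 | ethyl 3,3-dibromo-2-methylprop-2-enoate | CCOC(=O)C(C)=C(Br)Br | intermediate
3 | 3,3-dibromo-2-methylprop-2-enoic acid | CC(=C(Br)Br)C(=O)O | intermediate
4 | 3-bromofuran | Brc1ccoc1 | starting material
5 | 4-bromo-2-furaldehyde (4-bromofuran-2-carbaldehyde) | O=Cc1cc(Br)co1 | starting material
6 | 3-furyllithium | [Li]c1ccoc1 | intermediate
7 | (4-bromofuran-2-yl)(furan-3-yl)methanol, racemic | OC(c1ccoc1)c1cc(Br)co1 | intermediate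
8 | 4-bromo-2-(furan-3-ylmethyl)furan | Brc1coc(Cc2ccoc2)c1 | intermediate
9 | (S)-citronellal, (3S)-3,7-dimethyloct-6-enal | C[C@@H](CCC=C(C)C)CC=O | starting material
10 | (3S)-3,7-dimethylocta-1,6-dien-1-yl nonafluorobutane-1-sulfonate, E/Z mixture at C1=C2 | C[C@@H](CCC=C(C)C)C=COS(=O)(=O)C(F)(F)C(F)(F)C(F)(F)C(F)(F)F | intermediate
11 | (3S)-3,7-dimethyloct-6-en-1-yne | C#C[C@@H](C)CCC=C(C)C | intermediate
12 | lithium (3S)-3,7-dimethyloct-6-en-1-yn-1-ide | [Li]C#C[C@@H](C)CCC=C(C)C | intermediate
13 | [(3S)-3,7-dimethyloct-6-en-1-yn-1-yl]tri(propan-2-yl)silane | CC(C)[Si](C#C[C@@H](C)CCC=C(C)C)(C(C)C)C(C)C | intermediate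
14 | (2E,6S)-2,6-dimethyl-8-[tri(propan-2-yl)silyl]oct-2-en-7-yn-1-ol | CC(C)[Si](C#C[C@@H](C)CC/C=C(\C)CO)(C(C)C)C(C)C | intermediate
15 | [(3S,6E)-8-bromo-3,7-dimethyloct-6-en-1-yn-1-yl]tri(propan-2-yl)silane | CC(C)[Si](C#C[C@@H](C)CC/C=C(\C)CBr)(C(C)C)C(C)C | intermediate
16 | [(3S,6E)-3,7-dimethyldeca-6,9-dien-1-yn-1-yl]tri(propan-2-yl)silane | CC(C)[Si](C#C[C@@H](C)CC/C=C(\C)CC=C)(C(C)C)C(C)C | intermediate
17 | 9-{(4E,8S)-4,8-dimethyl-10-[tri(propan-2-yl)silyl]dec-4-en-9-yn-1-yl}-9-borabicyclo[3.3.1]nonane | CC(C)[Si](C#C[C@@H](C)CC/C=C(\C)CCCB1C2CCCC1CCC2)(C(C)C)C(C)C | intermediate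
18 | {(3S,6E)-10-[5-(furan-3-ylmethyl)furan-3-yl]-3,7-dimethyldec-6-en-1-yn-1-yl}tri(propan-2-yl)silane | CC(C)[Si](C#C[C@@H](C)CC/C=C(\C)CCCc1coc(Cc2ccoc2)c1)(C(C)C)C(C)C | intermediate
19 | 2-(furan-3-ylmethyl)-4-[(4E,8S)-4,8-dimethyldec-4-en-9-yn-1-yl]furan | C#C[C@@H](C)CC/C=C(\C)CCCc1coc(Cc2ccoc2)c1 | intermediate
20 | (1Z,3S,6E)-10-[5-(furan-3-ylmethyl)furan-3-yl]-3,7-dimethyldeca-1,6-dien-1-yl 3,3-dibromo-2-methylprop-2-enoate | BrC(Br)=C(C)C(=O)O/C=C\[C@@H](C)CC/C=C(\C)CCCc1coc(Cc2ccoc2)c1 | intermediate
21 | (5E)-4-bromo-5-{(2S,5E)-9-[5-(furan-3-ylmethyl)furan-3-yl]-2,6-dimethylnon-5-en-1-ylidene}-3-methylfuran-2(5H)-one | CC1=C(Br)/C(=C\[C@@H](C)CC/C=C(\C)CCCc2coc(Cc3ccoc3)c2)OC1=O | intermediate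
22 | (5E)-5-{(2S,5E)-9-[5-(furan-3-ylmethyl)furan-3-yl]-2,6-dimethylnon-5-en-1-ylidene}-3-methyl-4-(4,4,5,5-tetramethyl-1,3,2-dioxaborolan-2-yl)furan-2(5H)-one | CC1=C(B2OC(C)(C)C(C)(C)O2)/C(=C\[C@@H](C)CC/C=C(\C)CCCc2coc(Cc3ccoc3)c2)OC1=O | intermediate
23 | (5E)-5-{(2S,5E)-9-[5-(furan-3-ylmethyl)furan-3-yl]-2,6-dimethylnon-5-en-1-ylidene}-4-hydroxy-3-methylfuran-2(5H)-one | CC1=C(O)/C(=C\[C@@H](C)CC/C=C(\C)CCCc2coc(Cc3ccoc3)c2)OC1=O | intermediate
24 | (5E)-5-{(2S,5E)-9-[5-(furan-3-ylmethyl)furan-3-yl]-2,6-dimethylnon-5-en-1-ylidene}-3-methyl-2-oxo-2,5-dihydrofuran-4-yl hydrogen sulfate | CC1=C(OS(=O)(=O)O)/C(=C\[C@@H](C)CC/C=C(\C)CCCc2coc(Cc3ccoc3)c2)OC1=O | target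

Total step count: 15.
Longest linear sequence: 11 steps (steps 5–15, from (S)-citronellal 9).

Steps most likely to fail

Step 13 (Heck closure). The enol ester may fail to populate the s-cis rotamer in which palladium and the C5=C6 bond can meet, so the alkenylpalladium would be lost to reduction or oligomerisation. The palladium on C6 may also eliminate toward H-7, which erases the stereocentre, or palladium hydride may re-add and equilibrate the alkene geometry. The fallback uses known chemistry, sets out from alkyne 19 and rejoins at tetronic acid 23; it replaces the Heck closure by aldol addition and stereospecific anti elimination, which needs the chain one carbon shorter.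
- Anti-Markovnikov hydration of 19 (dicyclohexylborane, THF, 0 °C; NaBO3·4H2O) would give the homologous aldehyde (3S,6E)-10-[5-(furan-3-ylmethyl)furan-3-yl]-3,7-dimethyldec-6-enal F1.
- α-Benzoyloxylation with N-methyl-O-benzoylhydroxylamine hydrochloride (DMSO, rt) would give the 2-benzoyloxy aldehyde F2, and LiAlH4 (THF, 0 °C) the 1,2-diol F3.
- NaIO4 (THF/H2O), which spares furans, would excise the former alkyne terminus and leave the α-methyl aldehyde (2S,5E)-9-[5-(furan-3-ylmethyl)furan-3-yl]-2,6-dimethylnon-5-enal F4, whose aldehyde carbon is C6.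
- Addition of F4 to 5-lithio-4-methoxy-3-methylfuran-2(5H)-one (LiN(i-Pr)2, THF, −78 °C) would give the aldol adducts F5 as C5/C6 diastereomers.
- The pair with (5R,6R) or (5S,6S) configuration, separated by chromatography, would be dehydrated under Mitsunobu-type conditions (PPh3, diethyl azodicarboxylate, THF). H-5 and the activated oxygen on C6 leave antiperiplanar, so C7 ends cis to C4 and the E methyl tetronate F6 results; the other pair would give the Z isomer and is set aside.
- O-Demethylation with LiCl in DMF would return the route at 23.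

Step 14 (bromide to enol). The enol lactone may open, the C5=C6 geometry may be lost under the basic borylation and oxidation conditions, or the C4 boronate may protodeboronate. The fallback sets out from bromide 21 and rejoins at 23 by addition–elimination in place of C–B chemistry. Sodium 2-(trimethylsilyl)ethoxide (NaH, Me3SiCH2CH2OH, THF, −78 → −20 °C) would displace the C4 bromide to give the 2-(trimethylsilyl)ethyl tetronate F7. Bu4NF (THF, 0 °C) would then release 23 with loss of ethene and fluorotrimethylsilane.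

Step 12 (ruthenium-catalysed addition). Vinylidene formation at the α-branched alkyne may be slow, so that Markovnikov addition or erosion of the Z geometry competes, and the acidic halogenated acid may deactivate the catalyst. The fallback sets out from alkyne 19 and rejoins at enol ester 20 by forming the C–O bond from a stereodefined alkenylboron compound. Rhodium-catalysed trans-hydroboration ([Rh(cod)Cl]2, P(i-Pr)3, Et3N, pinacolborane, cyclohexane, rt) would give the (Z)-alkenyl pinacol boronate F8. KHF2 (MeOH/H2O) would convert it into the potassium (Z)-alkenyltrifluoroborate F9. Copper-catalysed oxidative coupling of F9 with acid 3 (CuBr, DMAP, 4 Å molecular sieves, O2, 60 °C), a Chan–Lam-type C–O coupling that retains alkene geometry, would give 20.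

Further compounds
F1 | step 13 | (3S,6E)-10-[5-(furan-3-ylmethyl)furan-3-yl]-3,7-dimethyldec-6-enal | O=CC[C@@H](C)CC/C=C(\C)CCCc1coc(Cc2ccoc2)c1
F2 | step 13 | (3S,6E)-10-[5-(furan-3-ylmethyl)furan-3-yl]-3,7-dimethyl-1-oxodec-6-en-2-yl benzoate, C2 epimers | O=CC(OC(=O)c1ccccc1)[C@@H](C)CC/C=C(\C)CCCc1coc(Cc2ccoc2)c1
F3 | step 13 | (3S,6E)-10-[5-(furan-3-ylmethyl)furan-3-yl]-3,7-dimethyldec-6-ene-1,2-diol, C2 epimers | OCC(O)[C@@H](C)CC/C=C(\C)CCCc1coc(Cc2ccoc2)c1
F4 | step 13 | (2S,5E)-9-[5-(furan-3-ylmethyl)furan-3-yl]-2,6-dimethylnon-5-enal | O=C[C@@H](C)CC/C=C(\C)CCCc1coc(Cc2ccoc2)c1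
F5 | step 13 | 5-{(2S,5E)-9-[5-(furan-3-ylmethyl)furan-3-yl]-1-hydroxy-2,6-dimethylnon-5-en-1-yl}-4-methoxy-3-methylfuran-2(5H)-one, diastereomers at C5 and C6 | COC1=C(C)C(=O)OC1C(O)[C@@H](C)CC/C=C(\C)CCCc1coc(Cc2ccoc2)c1
F6 | step 13 | (5E)-5-{(2S,5E)-9-[5-(furan-3-ylmethyl)furan-3-yl]-2,6-dimethylnon-5-en-1-ylidene}-4-methoxy-3-methylfuran-2(5H)-one | CC1=C(OC)/C(=C\[C@@H](C)CC/C=C(\C)CCCc2coc(Cc3ccoc3)c2)OC1=O
F7 | step 14 | (5E)-5-{(2S,5E)-9-[5-(furan-3-ylmethyl)furan-3-yl]-2,6-dimethylnon-5-en-1-ylidene}-3-methyl-4-[2-(trimethylsilyl)ethoxy]furan-2(5H)-one | CC1=C(OCC[Si](C)(C)C)/C(=C\[C@@H](C)CC/C=C(\C)CCCc2coc(Cc3ccoc3)c2)OC1=O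
F8 | step 12 | 2-{(1Z,3S,6E)-10-[5-(furan-3-ylmethyl)furan-3-yl]-3,7-dimethyldeca-1,6-dien-1-yl}-4,4,5,5-tetramethyl-1,3,2-dioxaborolane | CC1(C)OB(/C=C\[C@@H](C)CC/C=C(\C)CCCc2coc(Cc3ccoc3)c2)OC1(C)C
F9 | step 12 | potassium {(1Z,3S,6E)-10-[5-(furan-3-ylmethyl)furan-3-yl]-3,7-dimethyldeca-1,6-dien-1-yl}trifluoroborate | [K+].F[B-](F)(F)/C=C\[C@@H](C)CC/C=C(\C)CCCc1coc(Cc2ccoc2)c1
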